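# Fragransin B1 by twofold boronate homologation on a meso dihydrofuran

## Analysis of the target

Fragransin B1 (17) is a lignan built on a single oxolane ring. C2 and C5 each carry a 4-hydroxy-3,5-dimethoxyphenyl group, and C3 and C4 each carry a methyl group. All four ring carbons are stereocentres: the aryl groups are cis to each other, the methyl groups are cis to each other, and each methyl is trans to the neighbouring aryl group (2,3-trans, 3,4-cis, 4,5-trans). A mirror plane through the ring oxygen and the midpoint of the C3–C4 bond makes the molecule meso, (2S,3S,4R,5R), so only relative configuration has to be controlled. The sensitive sites are the two free, electron-rich phenols and the two benzylic C–O bonds of the ring, which ionise under acid (epimerisation at C2 and C5) and can be hydrogenolysed. The difficulty lies in placing four contiguous stereocentres on a small, flexible ring, with two eclipsing cis methyl groups both on the face opposite the aryl groups. The strategy reads the C3–CH3 and C4–CH3 bonds as a syn addition of two one-carbon units to the C3=C4 bond of a cis-2,5-diaryl-2,5-dihydrofuran from its open face; the mirror symmetry lets both carbons be treated in one operation.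

## Retrosynthetic reasoning

**17 ⇐ 16.** The two O–CH2Ph bonds are cut last. The free phenols of 17 would consume every organomagnesium and organolithium reagent of the route, so they are carried as benzyl ethers from the first step. Benzyl is inert to base, hydride, alkaline peroxide and the platinum catalyst and leaves under neutral hydrogenolysis. The forward step must cleave two aryl benzyl ethers without touching the benzylic C–O bonds of the ring.

**16 ⇐ 15 ⇐ 14 ⇐ 13.** Each methyl group is traced back, with no change of skeleton, to CH2–OSO2CH3, CH2–OH and finally CH2–B. Nothing is cut at a stereocentre. The purpose is to turn the methyl carbons into carbons that a boron homologation can deliver. The forward steps are an oxidation of primary C–B bonds, a sulfonylation and a hydride displacement at primary carbon, all remote from C2–C5.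

**13 ⇐ 10 + 11.** This is the central disconnection: the C3–CH2 and C4–CH2 bonds. They are exocyclic, equivalent by symmetry, and attached to stereocentres whose configuration is exactly that of a syn addition to a C3=C4 double bond. Cutting a ring bond instead would break the mirror symmetry and force the two halves to be made separately. The gain is that both methyl carbons come from one C1 reagent, 11, in one operation, and that the configuration of C3 and C4 passes from boron to carbon by a stereoretentive 1,2-shift. The forward reaction must load both boron atoms of 10 with the lithium carbenoid made from 11, stop at one carbon per boron, and let migration run ahead of any opening of the β-oxygenated boronate.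

**10 ⇐ 8 + 9.** Both C–B bonds are cut together, the retron of a metal-catalysed syn diboration. In 8 the two aryl groups stand on one face of a nearly flat ring, so a reagent that adds both boron atoms from one side can only use the other face. The four-stereocentre problem is thereby reduced to the cis relation of C2 and C5. The catalyst must be a phosphine-free zerovalent platinum source, because the phosphine complexes that serve for alkynes bind a 1,2-disubstituted alkene too weakly to turn over.

**8 ⇐ 7.** One ring C–O bond is cut, leaving a Z-configured ene-1,4-diol. Closure by dehydration needs no activating group, and the carbinol carbon that ionises is stabilised by both the aryl group and the double bond. The forward reaction must also give the cis isomer. Ionisation erases the configuration of one carbinol carbon, so both diastereomers of 7 pass through the same cation; the closure is then steered by the conformation of that cation and must be kept under kinetic control.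

**7 ⇐ 6 ⇐ 2 + 3, and 2 ⇐ 1.** The cis double bond comes from an alkyne by semihydrogenation. The two C(sp)–C(carbinol) bonds of 6 are cut to give two molecules of 2 and the two-carbon unit 3, which acts as a nucleophile at both ends in turn. This assembles the whole skeleton between C2 and C5 from 1 in two operations. The two carbinol centres form without mutual control, which the ionising ring closure makes irrelevant.

## Alternatives that were turned down

**Alternative 1:** The C2–C3 ring bond is disconnected. The precursor is the acyclic α-diazo ester A2, a dibenzylic ether that already holds the C4-methyl and C5-aryl stereocentres. A dirhodium tetracarboxylate with bulky carboxylate ligands would convert the diazo carbon into a carbenoid that inserts into a benzylic O–CH2 hydrogen through a five-membered transition state, closing the ring to ester A1.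
- For: ring formation and two stereocentres in one catalytic step, at a C–H bond activated by both the ether oxygen and the aryl group.
- Against: A2 needs its two stereocentres set beforehand and a diazo transfer onto a non-activated ester. A carbenoid next to a tertiary C–H bond is prone to 1,2-hydride shift to the unsaturated ester, and the electron-rich arenes offer it further targets. The configuration at C2 and C3 rests on a conformational preference in the insertion, not on a fixed element of the substrate. A1 still carries an ester at C3 that needs three operations to become methyl, and the two halves of a symmetric target are built separately.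
- Comparison: it is stronger in that the aryl-bearing carbons never pass through an ionisable allylic alcohol, so the cis relation of the aryl groups is not left to a cation. The chosen route offers instead one facial selection that fixes C3 and C4 together and delivers both methyl carbons at once.

**Alternative 2:** The C5–O bond of a γ-lactone is disconnected, with the second aryl group added later. Cyclobutanone A4 would be treated with a peracid; the benzylic ring carbon migrates to oxygen with retention and gives lactone A3.
- For: the aryl group and both methyl groups, already as methyl groups, are arranged on a rigid four-membered ring; the migration is stereoretentive, and the electron-rich benzylic carbon is the better migrating group.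
- Against: only half of the target is in A3. The second aryl group must be added to the lactone carbonyl as an aryl organometallic reagent and the lactol reduced; hydride normally enters anti to the C3 methyl, which places the new aryl group cis to it, the wrong relation at C2, and calls for a late epimerisation. A4 itself needs a [2+2] cycloaddition with an unactivated cis-alkene and control of its aryl-bearing carbon, and the peracid meets a very electron-rich arene.
- Comparison: on the methyl groups it is clearly stronger than the chosen route, which spends four steps after the key step turning C–B into C–H. The chosen route offers symmetry instead: both aryl-bearing centres and both methyl-bearing centres are made in pairs, and no centre has to be corrected.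

**Alternative 3:** O–C5 and C2–C3 are disconnected in a [3+2] annulation of the donor–acceptor cyclopropane A6 with aldehyde A7 (the same compound as 2) under a mild Lewis acid, giving diester A5. The carbonyl oxygen opens the cyclopropane at its benzylic carbon with inversion, and the malonate carbon then closes on the carbonyl carbon.
- For: convergent and catalytic, two ring bonds in one step, and the 2,5-cis relation of the aryl groups follows from the mechanism, which is where the chosen route is softest.
- Against: because the benzylic carbon is inverted, the 4,5-trans product requires the cyclopropane with aryl and methyl cis, the less accessible isomer. With so electron-rich a donor the opening drifts toward a free benzylic cation, which forfeits the stereospecificity. C3 arrives as a quaternary diester: one ester must be excised and the other reduced to methyl, and the surviving substituent must end up cis to the C4 methyl although it is flanked by an aryl group and a methyl group with no clear bias. That is four or five further steps with an unsolved stereocentre.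
- Comparison: the chosen strategy sets C3 and C4 together by one syn addition and never has to differentiate two groups on the same carbon.

Key step: step 6

Assumption (remark on the chemistry): diols 6 and 7 are used as mixtures of their dl and meso forms, because step 4 passes through a planar cation at the ionised carbinol carbon.

## Route

Step 1
Reactants: 1 syringaldehyde (4-hydroxy-3,5-dimethoxybenzaldehyde)
Product: 2 4-(benzyloxy)-3,5-dimethoxybenzaldehyde
Conditions: BnBr, K2CO3, DMF, 60 °C
Reagents that add atoms: benzyl bromide, BrCc1ccccc1
Why: Williamson ether synthesis; the phenoxide between two methoxy groups is still alkylated cleanly by a benzylic bromide, and the benzyl ether should withstand every later base, hydride and organometallic reagent.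

Step 2
Reactants: 2 4-(benzyloxy)-3,5-dimethoxybenzaldehyde (two equivalents, in two portions), 3 ethynylmagnesium bromide
Product: 6 1,4-bis[4-(benzyloxy)-3,5-dimethoxyphenyl]but-2-yne-1,4-diol (dl/meso mixture), via propargylic magnesium alkoxide 4 (not isolated), via alkynylmagnesium alkoxide 5 (not isolated)
Conditions: 2 (1 equiv), THF, 0 °C; EtMgBr (1.1 equiv), 40 °C; 2 (1 equiv), 0 °C to rt; aq NH4Cl
Reagents that add atoms: none
Why: Two successive Grignard additions: 3 adds to the aldehyde to give alkoxide 4, ethylmagnesium bromide removes the acetylenic proton to give 5, and its alkynyl carbon adds to the second portion of 2. The two carbinol centres form without mutual control, which is accepted because step 4 erases the configuration of the ionised centre.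

Step 3
Reactants: 6 1,4-bis[4-(benzyloxy)-3,5-dimethoxyphenyl]but-2-yne-1,4-diol
Product: 7 (Z)-1,4-bis[4-(benzyloxy)-3,5-dimethoxyphenyl]but-2-ene-1,4-diol (dl/meso mixture)
Conditions: H2 (1 atm), Pd/CaCO3 poisoned with Pb(OAc)2, quinoline, EtOAc, rt
Reagents that add atoms: none
Why: Lindlar semihydrogenation; syn delivery of hydrogen on the poisoned palladium surface should give the Z-alkene needed for five-membered ring closure, and the poisoned catalyst should not hydrogenolyse the benzyl ethers or the benzylic alcohols.

Step 4
Reactants: 7 (Z)-1,4-bis[4-(benzyloxy)-3,5-dimethoxyphenyl]but-2-ene-1,4-diol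
Product: 8 cis-(2R,5S)-2,5-bis[4-(benzyloxy)-3,5-dimethoxyphenyl]-2,5-dihydrofuran (meso)
Conditions: CSA (5 mol%), 4 Å MS, CH2Cl2 (0.02 M), −20 to 0 °C; then Et3N
Reagents that add atoms: none
Why: Acid-catalysed cyclodehydration of a Z-ene-1,4-diol by an SN1 path: either diastereomer of 7 ionises at one carbinol carbon to the same aryl-stabilised, U-shaped allylic cation, and the remaining hydroxyl closes the ring on its terminus. Closure through the conformer that keeps the hydrogen of the carbinol carbon on the crowded inner side of the cation and its aryl group outside (least allylic 1,3-strain) places both aryl groups on one face, so the cis isomer should predominate under kinetic control. Low temperature, catalytic acid and the amine quench should keep 8 from re-ionising, and any trans isomer is removed by chromatography.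

Step 5
Reactants: 8 cis-2,5-bis[4-(benzyloxy)-3,5-dimethoxyphenyl]-2,5-dihydrofuran, 9 bis(pinacolato)diboron
Product: 10 meso-2,5-bis[4-(benzyloxy)-3,5-dimethoxyphenyl]-3,4-bis(4,4,5,5-tetramethyl-1,3,2-dioxaborolan-2-yl)tetrahydrofuran (aryl groups cis; boryl groups cis and on the face opposite the aryl groups)
Conditions: Pt(dba)2 (5 mol%), toluene, 60 °C
Reagents that add atoms: none
Why: Platinum-catalysed syn diboration of a cyclic cis-alkene: the B–B bond adds oxidatively to phosphine-free zerovalent platinum, the alkene inserts into Pt–B, and C–B reductive elimination places both boron atoms on one face. Only the face opposite the two cis aryl groups is open, which sets C3 and C4 with boron trans to the aryl groups and should give the meso isomer alone.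

Step 6
Reactants: 10 meso-2,5-bis[4-(benzyloxy)-3,5-dimethoxyphenyl]-3,4-bis(pinacolboryl)tetrahydrofuran, 11 bromochloromethane
Product: 13 meso-2,5-bis[4-(benzyloxy)-3,5-dimethoxyphenyl]-3,4-bis[(pinacolboryl)methyl]tetrahydrofuran, via dilithium bis(chloromethyl)boronate complex 12 (not isolated)
Conditions: 11 (6 equiv), n-BuLi (5 equiv), THF, −78 °C; then rt, 16 h
Reagents that add atoms: none
Why: Twofold Matteson homologation, the known one-carbon insertion into secondary pinacol boronic esters and into vicinal bis(boronates) from alkene diboration. Bromine–lithium exchange on 11 at −78 °C gives chloromethyllithium in the presence of 10, and each Lewis-acidic boron captures one carbenoid to form the tetracoordinate complex 12. On warming, the ring carbon on each boron shifts to the CH2 carbon anti to the departing chloride, which forms the C3–CH2 and C4–CH2 bonds with retention at the migrating carbon. No ring is closed and no stereocentre is created: C3 and C4 keep the cis, trans-to-aryl arrangement set by the diboration, and the mirror symmetry of 10 makes the two events identical. The step needs a single insertion per boron (the carbenoid decomposes well below the temperature at which the 1,2-shift sets in, so the product never meets live carbenoid), migration of carbon rather than of a pinacol oxygen (the normal preference), and a 1,2-shift that runs ahead of loss of the ring alkoxide from the β-oxygenated complex. The last point is helped by chloride being far the better leaving group and by the ring, which holds the exocyclic C–B bond and the endocyclic C–O bond at a dihedral angle near 120°, short of the anti-periplanar alignment an elimination requires.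

Step 7
Reactants: 13 meso-2,5-bis[4-(benzyloxy)-3,5-dimethoxyphenyl]-3,4-bis[(pinacolboryl)methyl]tetrahydrofuran
Product: 14 meso-{2,5-bis[4-(benzyloxy)-3,5-dimethoxyphenyl]tetrahydrofuran-3,4-diyl}dimethanol
Conditions: H2O2 (30% aq), NaOH (2 M aq), THF, 0 °C to rt
Reagents that add atoms: hydrogen peroxide, OO
Why: Oxidation of primary alkylboronic esters: hydroperoxide adds to boron and the CH2 group migrates from boron to oxygen. No ring stereocentre is involved, and cold alkaline peroxide should leave the benzyl ethers and the arenes untouched.

Step 8
Reactants: 14 meso-{2,5-bis[4-(benzyloxy)-3,5-dimethoxyphenyl]tetrahydrofuran-3,4-diyl}dimethanol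
Product: 15 meso-{2,5-bis[4-(benzyloxy)-3,5-dimethoxyphenyl]tetrahydrofuran-3,4-diyl}bis(methylene) bis(methanesulfonate)
Conditions: MsCl, Et3N, CH2Cl2, 0 °C
Reagents that add atoms: methanesulfonyl chloride, CS(=O)(=O)Cl
Why: Sulfonylation of both primary alcohols through the sulfene is fast at 0 °C, so the second hydroxyl should be capped before it can displace the first mesylate.

Step 9
Reactants: 15 meso-{2,5-bis[4-(benzyloxy)-3,5-dimethoxyphenyl]tetrahydrofuran-3,4-diyl}bis(methylene) bis(methanesulfonate)
Product: 16 (2S,3S,4R,5R)-2,5-bis[4-(benzyloxy)-3,5-dimethoxyphenyl]-3,4-dimethyltetrahydrofuran (meso)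
Conditions: LiEt3BH (6 equiv), THF, 0 °C to rt
Reagents that add atoms: none
Why: SN2 displacement of primary sulfonates by hydride; the triethylborohydride attacks carbon in preference to sulfur, and the reaction takes place at exocyclic carbons, so the four ring stereocentres are untouched.

Step 10
Reactants: 16 (2S,3S,4R,5R)-2,5-bis[4-(benzyloxy)-3,5-dimethoxyphenyl]-3,4-dimethyltetrahydrofuran
Product: 17 fragransin B1, 4,4'-[(2S,3S,4R,5R)-3,4-dimethyltetrahydrofuran-2,5-diyl]bis(2,6-dimethoxyphenol) (meso)
Conditions: H2 (1 atm), Pd/C (10%), EtOAc, rt
Reagents that add atoms: none
Why: Hydrogenolysis of aryl benzyl ethers; in a neutral, aprotic solvent these should be cleaved much faster than the benzylic C–O bonds of the ring, and the reaction is stopped once both benzyl groups are gone.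

## Compound list

1 | syringaldehyde (4-hydroxy-3,5-dimethoxybenzaldehyde) | COc1cc(C=O)cc(OC)c1O | starting material
2 | 4-(benzyloxy)-3,5-dimethoxybenzaldehyde | COc1cc(C=O)cc(OC)c1OCc1ccccc1 | intermediate
3 | ethynylmagnesium bromide | C#C[Mg]Br | starting material
4 | bromomagnesium 1-[4-(benzyloxy)-3,5-dimethoxyphenyl]prop-2-yn-1-olate (racemic) | COc1cc(C(O[Mg]Br)C#C)cc(OC)c1OCc1ccccc1 | intermediate (not isolated)
5 | bromomagnesium 1-[4-(benzyloxy)-3,5-dimethoxyphenyl]-3-(bromomagnesio)prop-2-yn-1-olate (racemic) | COc1cc(C(O[Mg]Br)C#C[Mg]Br)cc(OC)c1OCc1ccccc1 | intermediate (not isolated)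
6 | 1,4-bis[4-(benzyloxy)-3,5-dimethoxyphenyl]but-2-yne-1,4-diol (dl/meso mixture, carbinol centres unassigned) | COc1cc(C(O)C#CC(O)c2cc(OC)c(OCc3ccccc3)c(OC)c2)cc(OC)c1OCc1ccccc1 | intermediate
7 | (Z)-1,4-bis[4-(benzyloxy)-3,5-dimethoxyphenyl]but-2-ene-1,4-diol (dl/meso mixture, carbinol centres unassigned) | COc1cc(C(O)/C=C\C(O)c2cc(OC)c(OCc3ccccc3)c(OC)c2)cc(OC)c1OCc1ccccc1 | intermediate
8 | cis-(2R,5S)-2,5-bis[4-(benzyloxy)-3,5-dimethoxyphenyl]-2,5-dihydrofuran (meso) | COc1cc([C@H]2O[C@@H](c3cc(OC)c(OCc4ccccc4)c(OC)c3)C=C2)cc(OC)c1OCc1ccccc1 | intermediate
9 | bis(pinacolato)diboron | CC1(C)OB(OC1(C)C)B1OC(C)(C)C(C)(C)O1 | starting material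
10 | meso-2,5-bis[4-(benzyloxy)-3,5-dimethoxyphenyl]-3,4-bis(4,4,5,5-tetramethyl-1,3,2-dioxaborolan-2-yl)tetrahydrofuran (boryl groups cis, trans to the aryl groups) | COc1cc([C@H]2O[C@@H](c3cc(OC)c(OCc4ccccc4)c(OC)c3)[C@H](B5OC(C)(C)C(C)(C)O5)[C@@H]2B5OC(C)(C)C(C)(C)O5)cc(OC)c1OCc1ccccc1 | intermediate (precursor of the key step)
11 | bromochloromethane | ClCBr | starting material
12 | dilithium salt of the bis(boronate) complex of 10 in which each boron carries an added chloromethyl group | COc1cc([C@H]2O[C@@H](c3cc(OC)c(OCc4ccccc4)c(OC)c3)[C@H]([B-]5(CCl)OC(C)(C)C(C)(C)O5)[C@@H]2[B-]5(CCl)OC(C)(C)C(C)(C)O5)cc(OC)c1OCc1ccccc1.[Li+].[Li+] | intermediate (not isolated)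
13 | meso-2,5-bis[4-(benzyloxy)-3,5-dimethoxyphenyl]-3,4-bis[(4,4,5,5-tetramethyl-1,3,2-dioxaborolan-2-yl)methyl]tetrahydrofuran | COc1cc([C@H]2O[C@@H](c3cc(OC)c(OCc4ccccc4)c(OC)c3)[C@H](CB5OC(C)(C)C(C)(C)O5)[C@@H]2CB5OC(C)(C)C(C)(C)O5)cc(OC)c1OCc1ccccc1 | intermediate (product of the key step)
14 | meso-{2,5-bis[4-(benzyloxy)-3,5-dimethoxyphenyl]tetrahydrofuran-3,4-diyl}dimethanol | COc1cc([C@H]2O[C@@H](c3cc(OC)c(OCc4ccccc4)c(OC)c3)[C@H](CO)[C@@H]2CO)cc(OC)c1OCc1ccccc1 | intermediate
15 | meso-{2,5-bis[4-(benzyloxy)-3,5-dimethoxyphenyl]tetrahydrofuran-3,4-diyl}bis(methylene) bis(methanesulfonate) | COc1cc([C@H]2O[C@@H](c3cc(OC)c(OCc4ccccc4)c(OC)c3)[C@H](COS(C)(=O)=O)[C@@H]2COS(C)(=O)=O)cc(OC)c1OCc1ccccc1 | intermediate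
16 | (2S,3S,4R,5R)-2,5-bis[4-(benzyloxy)-3,5-dimethoxyphenyl]-3,4-dimethyltetrahydrofuran (meso) | COc1cc([C@H]2O[C@@H](c3cc(OC)c(OCc4ccccc4)c(OC)c3)[C@H](C)[C@@H]2C)cc(OC)c1OCc1ccccc1 | intermediate
17 | fragransin B1, 4,4'-[(2S,3S,4R,5R)-3,4-dimethyltetrahydrofuran-2,5-diyl]bis(2,6-dimethoxyphenol) (meso) | COc1cc([C@H]2O[C@@H](c3cc(OC)c(O)c(OC)c3)[C@H](C)[C@@H]2C)cc(OC)c1O | target

## Step count and least certain steps

Total step count: 10. Longest linear sequence: 10 steps (1 to 17); the route is linear, with 2 used twice in step 2.

**Step 6 (key step).** The most likely failure is incomplete insertion. Once the first boron has become an anionic complex, the neighbouring cis boron is shielded and electrostatically deactivated, and the short-lived carbenoid may decompose before the second addition, leaving mono-homologated material. A slower background process is fragmentation of the β-oxygenated complex with opening of the ring. The fallback is a two-stage homologation that sets out from 10. Dichloromethyllithium, preformed from CH2Cl2 and n-BuLi in THF at −100 °C, is stable at that temperature and can be used in excess until both boron atoms are complexed. ZnCl2 and warming should then give 2,5-bis[4-(benzyloxy)-3,5-dimethoxyphenyl]-3,4-bis[chloro(pinacolboryl)methyl]tetrahydrofuran F1, with the ring configuration of 10 and the two chlorine-bearing carbons as a mixture of no consequence. KHB(OiPr)3 then transfers hydride to boron, and a 1,2-shift of hydride with loss of chloride removes the halogen; the route is rejoined at 13.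

**Step 4.** The most likely failure is erosion of the cis selectivity. The cation may close through both conformers, the product may re-ionise and equilibrate toward a mixture of isomers, or a 1,2-hydride shift within the cation may divert material to a ketone. The fallback replaces the stereoconvergent ionisation by a stereospecific closure and sets out from 7. The dl diastereomer, (Z)-(1S*,4S*)-1,4-bis[4-(benzyloxy)-3,5-dimethoxyphenyl]but-2-ene-1,4-diol F2 (racemic), is separated from the meso form by chromatography and cyclised by an intramolecular Mitsunobu reaction (PPh3, DIAD, THF, 0 °C). Substitution with inversion at one carbinol carbon of the dl diol leads to the cis ring, and the ionic path has the same preference, so both mechanisms converge on 8.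

**Step 5.** The most likely failure is slow insertion of the 1,2-disubstituted ring alkene into the Pt–B bond. β-Hydride elimination from the platinum alkyl, which has a syn hydrogen at the benzylic carbon, could then cause double-bond migration into conjugation with an aryl group or dehydrogenative borylation. The fallback sets out from 8 and uses bis(catecholato)diboron, the more electrophilic diboron reagent, with the same phosphine-free platinum catalyst under milder conditions. It should give meso-2,5-bis[4-(benzyloxy)-3,5-dimethoxyphenyl]-3,4-bis(1,3,2-benzodioxaborol-2-yl)tetrahydrofuran F3, and exchange of the diol on boron with pinacol returns to 10.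

**Step 9.** The most likely failure is attack of hydride at sulfur instead of carbon. This unmasks an alkoxide that displaces the neighbouring cis mesylate and closes a second, fused ether ring; the same cyclisation can already intrude during step 8. The fallback avoids oxygen-activated intermediates altogether and sets out from 13. PhLi converts both boronic esters into the dilithium bis(phenylboronate) complex of 13 F4. Single-electron oxidation by a photoexcited iridium catalyst (for example Ir(ppy)2(dtbbpy)PF6, blue light, MeOH/acetone) releases the primary alkyl radicals, which take a hydrogen atom from thiophenol. This radical protodeboronation of primary pinacol boronic esters returns to the route at 16 and bypasses 14 and 15.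

**Step 10.** The most likely failure is over-reduction. Once the phenols are free, the benzylic C–O bonds of the ring become more prone to hydrogenolytic opening. The fallback sets out from 16 and removes the benzyl groups without hydrogen: BCl3 with pentamethylbenzene as scavenger of the benzyl cation, CH2Cl2, −78 °C, giving 17 directly. Should the Lewis acid ionise a ring C–O bond, re-closure favours the arrangement with each aryl group trans to its neighbouring methyl, which is that of the target.

## Further compounds

F1 | step 6 | 2,5-bis[4-(benzyloxy)-3,5-dimethoxyphenyl]-3,4-bis[chloro(4,4,5,5-tetramethyl-1,3,2-dioxaborolan-2-yl)methyl]tetrahydrofuran (ring configuration as in 10; chlorine-bearing carbons unassigned) | COc1cc([C@H]2O[C@@H](c3cc(OC)c(OCc4ccccc4)c(OC)c3)[C@H](C(Cl)B5OC(C)(C)C(C)(C)O5)[C@@H]2C(Cl)B5OC(C)(C)C(C)(C)O5)cc(OC)c1OCc1ccccc1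
F2 | step 4 | (Z)-(1S*,4S*)-1,4-bis[4-(benzyloxy)-3,5-dimethoxyphenyl]but-2-ene-1,4-diol (dl diastereomer, racemic; one enantiomer drawn) | COc1cc([C@@H](O)/C=C\[C@H](O)c2cc(OC)c(OCc3ccccc3)c(OC)c2)cc(OC)c1OCc1ccccc1
F3 | step 5 | meso-2,5-bis[4-(benzyloxy)-3,5-dimethoxyphenyl]-3,4-bis(1,3,2-benzodioxaborol-2-yl)tetrahydrofuran (boryl groups cis, trans to the aryl groups) | COc1cc([C@H]2O[C@@H](c3cc(OC)c(OCc4ccccc4)c(OC)c3)[C@H](B5Oc6ccccc6O5)[C@@H]2B5Oc6ccccc6O5)cc(OC)c1OCc1ccccc1
F4 | step 9 | dilithium salt of the bis(boronate) complex of 13 in which each boron carries an added phenyl group | COc1cc([C@H]2O[C@@H](c3cc(OC)c(OCc4ccccc4)c(OC)c3)[C@H](C[B-]5(c6ccccc6)OC(C)(C)C(C)(C)O5)[C@@H]2C[B-]5(c6ccccc6)OC(C)(C)C(C)(C)O5)cc(OC)c1OCc1ccccc1.[Li+].[Li+]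
F0 | step 10 | none | none
A1 | alternative 1 | methyl 2,5-bis[4-(benzyloxy)-3,5-dimethoxyphenyl]-4-methyltetrahydrofuran-3-carboxylate (2,5-cis, 2,3-trans, 3,4-cis; racemic) | COc1cc([C@H]2O[C@@H](c3cc(OC)c(OCc4ccccc4)c(OC)c3)[C@H](C)[C@@H]2C(=O)OC)cc(OC)c1OCc1ccccc1
A2 | alternative 1 | methyl 4-[4-(benzyloxy)-3,5-dimethoxybenzyloxy]-4-[4-(benzyloxy)-3,5-dimethoxyphenyl]-2-diazo-3-methylbutanoate (C3 and C4 configured as C4 and C5 of A1; racemic) | COc1cc(CO[C@@H](c2cc(OC)c(OCc3ccccc3)c(OC)c2)[C@H](C)C(=[N+]=[N-])C(=O)OC)cc(OC)c1OCc1ccccc1
A3 | alternative 2 | 5-[4-(benzyloxy)-3,5-dimethoxyphenyl]-3,4-dimethyldihydrofuran-2(3H)-one (4,5-trans, 3,4-cis; racemic) | O=C1O[C@@H](c2cc(OC)c(OCc3ccccc3)c(OC)c2)[C@H](C)[C@@H]1C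
A4 | alternative 2 | 2-[4-(benzyloxy)-3,5-dimethoxyphenyl]-3,4-dimethylcyclobutan-1-one (2,3-trans, 3,4-cis; racemic) | O=C1[C@@H](c2cc(OC)c(OCc3ccccc3)c(OC)c2)[C@H](C)[C@@H]1C
A5 | alternative 3 | dimethyl 2,5-bis[4-(benzyloxy)-3,5-dimethoxyphenyl]-4-methyltetrahydrofuran-3,3-dicarboxylate (2,5-cis, 4,5-trans; racemic) | COc1cc([C@H]2O[C@@H](c3cc(OC)c(OCc4ccccc4)c(OC)c3)[C@H](C)C2(C(=O)OC)C(=O)OC)cc(OC)c1OCc1ccccc1
A6 | alternative 3 | dimethyl cis-2-[4-(benzyloxy)-3,5-dimethoxyphenyl]-3-methylcyclopropane-1,1-dicarboxylate (racemic) | COC(=O)C1(C(=O)OC)[C@H](c2cc(OC)c(OCc3ccccc3)c(OC)c2)[C@@H]1C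
A7 | alternative 3 | 4-(benzyloxy)-3,5-dimethoxybenzaldehyde (identical with 2) | COc1cc(C=O)cc(OC)c1OCc1ccccc1
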